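(The earlier runs and the new flask are calculated for substances that don't exist.)

The vessel, stirred at constant volume and temperature, takes substrate in 2 equal portions 50 h apart, while catalyst meets added ligand.

| setting | birch | larch | alder | flask |
|---|---|---|---|---|
| substrate | 0.10 M (in portions, 2) | 0.10 M (in portions, 2) | 0.10 M (in portions, 2) | 0.10 M (in portions, 2) |
| free catalyst | 2.9 mol% | 2.9 mol% | 5.8 mol% | 2.9 mol% |
| added ligand | 6.9 mM | 11 mM | 4.9 mM | 4.9 mM |
| remark | run made earlier; portions every 50 h | run made earlier; portions every 50 h | run made earlier; portions every 50 h | the portions of substrate follow each other after 50 h, the first at the start |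
| time |  |  |  | 4.0 d |

| run | time / d | product / % | substrate / % |
|---|---|---|---|
| birch | 0.167 | 20.5 | 28.8 |
| birch | 0.500 | 37.3 | 11.9 |
| birch | 0.833 | 43.5 | 6.7 |
| birch | 1.25 | 45.5 | 4.4 |
| birch | 2.08 | 46.3 | 3.3 |
| birch | 2.50 | 56.5 | 44.1 |
| birch | 3.00 | 65.6 | 34.1 |
| larch | 0.167 | 19.1 | 30.2 |
| larch | 0.500 | 35.5 | 14.6 |
| larch | 0.833 | 40.2 | 10.3 |
| larch | 1.25 | 42.6 | 7.6 |
| larch | 2.08 | 44.1 | 5.7 |
| larch | 2.50 | 48.6 | 51.4 |
| larch | 3.00 | 54.2 | 45.6 |
| alder | 0.625 | 46.8 | 3.2 |
| alder | 1.25 | 47.4 | 2.5 |
| alder | 2.08 | 47.9 | 2.8 |
| alder | 2.50 | 81.8 | 18.8 |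
| alder | 3.00 | 92.2 | 7.7 |

(each reading ± 0.3 percentage points)

* concentration of product at 4.0 d, in M
* concentration of substrate at 4.0 d, in M

- a species is counted by the substrate in it: one idle complex B counts as two
- the analysis behind the earlier runs scatters by 0.3 percentage points, standard deviation
- what may be going on: substrate + free catalyst <-> catalyst intermediate A; catalyst intermediate A <-> catalyst intermediate B; catalyst intermediate B <-> free catalyst + product; free catalyst + added ligand <-> idle complex A; substrate + catalyst intermediate A <-> idle complex B

On the first rung stands the catalyst round: at 2.08 d, birch's product and substrate sum to 49.6 % of the charge, with half of it added, so the catalyst forms hold little. Next comes relaxation: substrate falls towards an equilibrium fraction, read from alder as 5.01 %. Birch's first reading gives the gap to equilibrium a pseudo-first-order rate of 3.54 /d, or 1.22 /mM/d per unit of catalyst. Birch's second portion relaxes at 0.591 /d, which reads as 0.484 mM of active catalyst. Second-order capture by ligand, taken as one-way, then reads as 0.124 /mM/d. In the flask, this reading puts the time constant of capture near 1.65 d, slower than relaxation and shorter than the interval. So the second portion relaxes on fading catalyst.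

My own reckoning uses the relaxation exponent, the rate per unit of catalyst times mean active catalyst times the second portion's duration. In the flask, by this estimate, active catalyst falls from 1.09 mM to 0.565 mM, with 0.774 mM at mid-time. That gives an exponent of 1.81 and substrate 12.8 %. The mean of the two ends is higher and gives 11.8 %, so the choice of mean moves the estimate by 1.00 percentage point.

The forecast, citing “slow, nearly irreversible capture of catalyst by ligand”, gave product 0.0865 M (0.083 M to 0.09 M) and substrate 0.0133 M (0.01 M to 0.017 M), a substrate fraction above mine.

The flask gives product 0.0877 M and substrate 0.0122 M.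

    substrate + free catalyst ⇌ catalyst intermediate A (K = 6.70 /M, k = 350 /M/h)
    catalyst intermediate A ⇌ catalyst intermediate B (K = 1.20, k = 110 /h)
    catalyst intermediate B ⇌ free catalyst + product (K = 2.30 M, k = 14.0 /h)
    free catalyst + added ligand ⇌ idle complex A (K = 2300 /M, k = 10.0 /M/h)
    substrate + catalyst intermediate A ⇌ idle complex B, settled at all times (K = 9.10 /M)

The flask's first portion ran down to substrate 2.82 % of the whole charge by 2.08 d, with idle complex A then holding 72.6 % of the catalyst. The second portion ran on while that share rose to 79.4 % at 4.00 d. Against the equilibrium fraction read from alder, the flask's exponent comes to 1.90, and ligand at 5.18 mM moves the flask's substrate by a tenth of itself. The neighbour with 0.0012 M of ligand has 1.70 mM of catalyst charged beyond that ligand; taken as its active catalyst, this gives an estimated exponent of 3.98 and substrate 5.90 %, and that neighbour holds substrate 5.19 % at 4.00 d.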